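## Analysis of the target

The target is a trans-fused daucane: a cyclopentane (C1–C5) fused through the C1–C5 bond to a cycloheptene (C1, C5–C10) whose only alkene is C8=C9, with methyl C14 on C8 and methyl C15 on C1 (daucane numbering, used for all intermediates below). It has six stereocentres: quaternary C1 (C15 β), C2 (acetate α), the fully substituted carbinol C4 (OH β, isopropyl α), C5 (H α), C6 (angelate α) and C10 (benzoate β). Around C5 the oxygens on C4 and C6 are 1,3-syn and the C5–C1 bond is anti to both; the ring fusion is trans. Three different acyl groups sit on three secondary oxygens (O2, O6, O10) beside a free tertiary hydroxyl, so each oxygen must be distinguishable when it is acylated. The sensitive groups are the angelate (Z to E isomerisation under nucleophilic or basic conditions), the allylic benzoate at C10 (ionisation by acid or zerovalent palladium), and the C4 oxygen, which is β to C2 and is open to elimination or retro-aldol cleavage while C2 is a ketone. The hard parts are the quaternary C1, which carries four different carbon substituents and is flanked by three stereocentres, and the tetrasubstituted C4. The strategy rests on the fact that C4 is 1,5 to C3 across the C2 carbonyl. If C2–C3 is an acyl carbene on C1 and C4 is a silyl-protected secondary carbinol on C5, the C3–C4 bond can replace the C4–H bond with retention. C4 can then be made as an ordinary secondary alcohol, and the five-membered ring is closed last on a cycloheptene that already carries both unsaturated esters.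

## Retrosynthetic reasoning

**O2 and the C2 carbinol (28, 27, 26, 25).** The acetate is put on last, on diol 27, where only the secondary O2 can be acylated. The C2 hydroxyl is α, so hydride must arrive on the β face of the C2 ketone, the face that carries C15. An external hydride would prefer the other face, and an SN2 inversion at the neopentyl C2 is not attractive. The C4 hydroxyl, which is β, is therefore freed first (26 from 25) and used to deliver hydride intramolecularly.

**C3–C4 (25 from 24).** This is the only ring bond of the cyclopentane that can be made by replacing a hydrogen on an existing stereocentre. Cutting it turns the tetrasubstituted C4 into a secondary silyl ether and the ring into a diazoketone on C1. The forward reaction must insert into C4–H alone and leave the alkene, the two esters and the other C–H bonds untouched.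

**C2–C3 and the C2 acid (24, 23, 22, 21, 20).** The diazoketone comes from acid 22 by acylation of a one-carbon diazo unit through acid chloride 23. The acid is carried as the tert-butyl ester 20 because this group survives hydride, Grignard, metathesis, oxidation and acylation conditions and can be removed without protic acid or base (through silyl ester 21).

**O10, O6 and the C10 configuration (20, 18, 17, 14, 13).** The benzoate comes from 19 and alcohol 18, the angelate from 15 (through 16) and the enone alcohol 14. Diol 13 has two secondary hydroxyls of similar hindrance; oxidising only the allylic one to enone 14 tells them apart. The same detour makes C10 a ketone, so its configuration is set by a reagent-controlled reduction (17 to 18) and not inherited from an earlier addition.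

**C8=C9 (13 from 12).** The alkene is the one ring bond with no stereocentre at either end, and a metathesis there needs only a vinyl and a methallyl group. The forward step must close a seven-membered ring onto a 1,1-disubstituted alkene.

**C9–C10 and release of O6 (12, 11, 10).** In lactone 10 the lactone carbonyl is C10 and the ring oxygen is O6. Reduction to lactol 11 and vinyl addition give the C10 carbinol and free O6 in two steps, with the C2 ester untouched.

**C1–C15 and C1–C2 (10, 9, 8).** The quaternary centre is built on the γ-lactone 8, whose substituents at C5 and C6 are cis. Two successive enolate reactions, methylation then tert-butoxycarbonylation, put the second group on the open face, trans to both substituents. The order decides the configuration: the ester must come last.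

**C6–C7 (8, 7, 6).** Methallylation of aldehyde 6 sets C6 and brings in C7, C8 and C14. The required carbinol is anti to the C1 arm and 1,3-syn to O4, which is against the Felkin–Anh preference of 6, so a chiral allylborane is used. Lactonisation of 7 then masks O6 and gives the template 8.

**C1–C5 and C4 (6, 5, 4, 3, 2, 1).** The C1–C5 bond is made while C1 is still a methylene: anti-selective alkylation of the dianion of hydroxy ester 2 with bromoacetate 3 gives 4. The methyl ester is the future C6 and the tert-butyl ester the future C10. C4 comes from catalytic asymmetric hydrogenation of keto ester 1, and silylation (5) installs the group that later activates C4–H.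

## Alternatives that were turned down

**Alternative 1:** Büchner ring expansion. The disconnection cuts C1–C5 and C1–C10 at once, so the seven-membered ring comes from a p-tolyl ring. In the forward step the metal carbene from the α-diazo ethyl ketone A1 adds to the ipso–ortho bond of the arene, and the norcaradiene opens to the dihydroazulenone A2. In its favour, A1 is a short reach from simple aromatic ketone chemistry, and one step gives the whole carbon skeleton with C14, C15 and the quaternary C1. Against it, A2 is a cycloheptatriene with C5 sp2 and no oxygen at C6 or C10. The trans ring fusion, both ring oxygens with their configurations, and the removal of two of three conjugated double bonds would all have to be done on a triene that equilibrates with its norcaradiene and shifts hydrogen. The carbene also carries a methyl group, so 1,2-hydride shift competes, and its facial choice rests on C4 alone. On step count to the skeleton this route is clearly stronger than the chosen one. The chosen route instead brings all seven-membered-ring stereocentres and both esters to its key step, so that only three functional-group steps follow it.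

**Alternative 2:** [2,3]-Wittig ring expansion. The disconnection cuts C6–C7 and reconnects O to C9, so the cycloheptene comes from a tetrahydropyran. In the forward step tin–lithium exchange on stannane A3 gives an α-alkoxy carbanion at C6 that attacks the terminal carbon of the isopropenyl group on C9 and gives A4. In its favour, one stereospecific step gives the carbocycle, the C8=C9 alkene (cis by ring constraint) and the free, already differentiated C6 hydroxyl; here it is stronger than the chosen route, which needs a chiral reagent for C6 and a separate metathesis. Against it, A3 must already contain C1, C2, C4, C5 and C10 on a cyclopentane, so the two hardest centres (quaternary C1 and tetrasubstituted C4) are solved elsewhere by unspecified means. The shift must pass through a bicyclic transition state from a ring-bound oxygen, with [1,2]-shift and elimination as competitors. A4 carries three different protecting groups that must be exchanged one by one for acetate, benzoate and angelate. The chosen route makes C4 stereospecifically in its key step and has the esters in place beforehand.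

**Alternative 3:** Conjugate addition and trapping on a cycloheptadienone. The disconnection cuts C4–C5 and C1–C2 on a preformed ring. In the forward step a masked acetyl anion, delivered as a cuprate, adds to C5 of dienone A5 anti to the C6 silyloxy group, and the enolate is trapped at C1 by a one-carbon aldehyde to give A6. In its favour, the step is convergent, sets C5 and C1 from the single stereocentre C6, and uses a well-known reaction type; the route is probably shorter than the chosen one. Against it, the five-membered ring is still open after the key step. C4 must then be made by adding an isopropyl nucleophile to a hindered, enolisable ketone, and C2 and C10 by substrate-controlled ketone reductions. The trapping also has to form a quaternary centre on a tetrasubstituted enolate next to the new C5 substituent. The chosen route is longer, but it sets C4 by asymmetric hydrogenation and transfers it with retention, and it sets C10 under reagent control.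

Key step: step 17

Remark: TBS is tert-butyldimethylsilyl; C10 in 12 and 13 is carried as a mixture of epimers, which converges in step 11.

## Steps

Step 1
Reactants: 1 methyl 4-methyl-3-oxopentanoate
Product: 2 methyl (3S)-3-hydroxy-4-methylpentanoate
Conditions: H2 (50 atm), RuCl2[(R)-BINAP] (0.1 mol%), MeOH, 50 °C
Reagents that add atoms: none
Why: Noyori asymmetric hydrogenation of a β-keto ester; the ester carbonyl chelates ruthenium and the (R)-BINAP complex should deliver hydrogen to the face that gives the (S)-carbinol (S because isopropyl outranks CH2CO2Me), which becomes C4.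

Step 2
Reactants: 2 methyl (3S)-3-hydroxy-4-methylpentanoate; 3 tert-butyl bromoacetate
Product: 4 4-tert-butyl 1-methyl (2R)-2-[(1R)-1-hydroxy-2-methylpropyl]butanedioate
Conditions: LiN(iPr)2 (2.2 equiv), THF, −78 → −20 °C; then 3, THF/DMPU, −78 → −20 °C
Reagents that add atoms: tert-butyl bromoacetate (3), BrCC(=O)OC(C)(C)C
Why: Fráter–Seebach alkylation; the dilithium alkoxide–enolate is a rigid six-membered chelate and the halide attacks C5 on the face away from the isopropyl group, giving the anti product. The tert-butyl ester keeps the new carboxyl (future C10) distinct from the methyl ester (future C6).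

Step 3
Reactants: 4 4-tert-butyl 1-methyl (2R)-2-[(1R)-1-hydroxy-2-methylpropyl]butanedioate
Product: 5 4-tert-butyl 1-methyl (2R)-2-[(1R)-1-(TBS-oxy)-2-methylpropyl]butanedioate
Conditions: TBSOTf, 2,6-lutidine, CH2Cl2, −78 → 0 °C
Reagents that add atoms: tert-butyldimethylsilyl trifluoromethanesulfonate, CC(C)(C)[Si](C)(C)OS(=O)(=O)C(F)(F)F
Why: Silylation of a hindered secondary alcohol with a silyl triflate and a hindered base; both esters are inert at this temperature, and this silyl ether is the group that later activates C4–H.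

Step 4
Reactants: 5 4-tert-butyl 1-methyl (2R)-2-[(1R)-1-(TBS-oxy)-2-methylpropyl]butanedioate
Product: 6 tert-butyl (3R,4R)-4-(TBS-oxy)-3-formyl-5-methylhexanoate
Conditions: iBu2AlH (1.1 equiv), CH2Cl2, −78 °C; MeOH, aq. potassium sodium tartrate
Reagents that add atoms: none
Why: Partial reduction of a methyl ester with iBu2AlH; its tetrahedral aluminate persists at −78 °C until work-up, and the tert-butyl ester reacts far more slowly. The aldehyde is used at once because C5 is epimerisable.

Step 5
Reactants: 6 tert-butyl (3R,4R)-4-(TBS-oxy)-3-formyl-5-methylhexanoate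
Product: 8 (4S,5S)-4-[(1R)-1-(TBS-oxy)-2-methylpropyl]-5-(2-methylprop-2-en-1-yl)oxolan-2-one, via hydroxy ester 7 (not isolated)
Conditions: (−)-Ipc2B(methallyl) [from methallylmagnesium chloride and (−)-Ipc2BOMe, Et2O, −78 °C → rt], Et2O, −78 °C; NaOH, H2O2; then CSA (10 mol%), CH2Cl2, rt
Reagents that add atoms: methallylmagnesium chloride, C=C(C)C[Mg]Cl
Why: Brown allylboration through a chair six-membered transition state in which the isopinocampheyl groups, not the substrate, choose the aldehyde face; the reagent from (+)-α-pinene should give (S)-C6 against the Felkin–Anh preference. Acid-catalysed 5-exo lactonisation of 7 onto the tert-butyl ester then masks O6 and leaves the C5 and C6 substituents cis.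

Step 6
Reactants: 8 (4S,5S)-4-[(1R)-1-(TBS-oxy)-2-methylpropyl]-5-(2-methylprop-2-en-1-yl)oxolan-2-one
Product: 9 (3RS,4S,5S)-4-[(1R)-1-(TBS-oxy)-2-methylpropyl]-3-methyl-5-(2-methylprop-2-en-1-yl)oxolan-2-one
Conditions: LiN(iPr)2, THF, −78 °C; MeI, −78 → −40 °C
Reagents that add atoms: iodomethane, CI
Why: Alkylation of a lactone lithium enolate; the configuration at C1 does not matter here because this centre is enolised again in step 7.

Step 7
Reactants: 9 (3RS,4S,5S)-4-[(1R)-1-(TBS-oxy)-2-methylpropyl]-3-methyl-5-(2-methylprop-2-en-1-yl)oxolan-2-one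
Product: 10 tert-butyl (3S,4S,5S)-4-[(1R)-1-(TBS-oxy)-2-methylpropyl]-3-methyl-5-(2-methylprop-2-en-1-yl)-2-oxooxolane-3-carboxylate
Conditions: LiN(iPr)2, THF, −78 → −40 °C; Boc2O, −78 °C → rt
Reagents that add atoms: di-tert-butyl dicarbonate, CC(C)(C)OC(=O)OC(=O)OC(C)(C)C
Why: C-acylation of a tetrasubstituted lactone enolate (Claisen-type); both ring substituents sit on one face, so the electrophile should enter from the other. The ester (C2) then ends trans to the C4 arm and methyl C15 cis, which fixes the quaternary C1.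

Step 8
Reactants: 10 tert-butyl (3S,4S,5S)-4-[(1R)-1-(TBS-oxy)-2-methylpropyl]-3-methyl-5-(2-methylprop-2-en-1-yl)-2-oxooxolane-3-carboxylate
Product: 11 tert-butyl (3S,4S,5S)-4-[(1R)-1-(TBS-oxy)-2-methylpropyl]-2-hydroxy-3-methyl-5-(2-methylprop-2-en-1-yl)oxolane-3-carboxylate (both anomers)
Conditions: iBu2AlH (1.2 equiv), CH2Cl2, −78 °C
Reagents that add atoms: none
Why: Reduction of a lactone to the lactol with iBu2AlH at low temperature; the neopentyl tert-butyl ester is too hindered and too poor an electrophile to compete.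

Step 9
Reactants: 11 tert-butyl (3S,4S,5S)-4-[(1R)-1-(TBS-oxy)-2-methylpropyl]-2-hydroxy-3-methyl-5-(2-methylprop-2-en-1-yl)oxolane-3-carboxylate
Product: 12 tert-butyl (2S,3S,4S)-3-[(1R)-1-(TBS-oxy)-2-methylpropyl]-4-hydroxy-2-[(1RS)-1-hydroxyprop-2-en-1-yl]-2,6-dimethylhept-6-enoate
Conditions: CH2=CHMgBr (4 equiv), THF, −20 → 0 °C
Reagents that add atoms: vinylmagnesium bromide, C=C[Mg]Br
Why: Grignard addition to the hydroxy aldehyde tautomer of a lactol forms C9–C10 and frees O6; the C10 configuration formed here is not relied on. The temperature is kept at or below 0 °C so that the magnesium aldolate next to the quaternary carbon does not fragment by retro-aldol.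

Step 10
Reactants: 12 tert-butyl (2S,3S,4S)-3-[(1R)-1-(TBS-oxy)-2-methylpropyl]-4-hydroxy-2-[(1RS)-1-hydroxyprop-2-en-1-yl]-2,6-dimethylhept-6-enoate
Product: 13 tert-butyl (1S,2RS,6S,7S)-7-[(1R)-1-(TBS-oxy)-2-methylpropyl]-2,6-dihydroxy-1,4-dimethylcyclohept-3-ene-1-carboxylate
Conditions: second-generation Grubbs catalyst (5 mol%), CH2Cl2 (5 mM), 40 °C
Reagents that add atoms: none
Why: Ring-closing metathesis; ruthenium loads on the monosubstituted vinyl group and closes onto the 1,1-disubstituted alkene, giving the trisubstituted C8=C9 bond of the seven-membered ring with loss of ethene. The quaternary C1 and the two neighbouring branches pre-organise the chain.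

Step 11
Reactants: 13 tert-butyl (1S,2RS,6S,7S)-7-[(1R)-1-(TBS-oxy)-2-methylpropyl]-2,6-dihydroxy-1,4-dimethylcyclohept-3-ene-1-carboxylate
Product: 14 tert-butyl (1S,6S,7S)-7-[(1R)-1-(TBS-oxy)-2-methylpropyl]-6-hydroxy-1,4-dimethyl-2-oxocyclohept-3-ene-1-carboxylate
Conditions: MnO2 (20 equiv), CH2Cl2, rt
Reagents that add atoms: none
Why: MnO2 oxidises only the allylic alcohol at C10, so both C10 epimers converge on one enone and O6 becomes the only free hydroxyl.

Step 12
Reactants: 14 tert-butyl (1S,6S,7S)-7-[(1R)-1-(TBS-oxy)-2-methylpropyl]-6-hydroxy-1,4-dimethyl-2-oxocyclohept-3-ene-1-carboxylate; 15 angelic acid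
Product: 17 tert-butyl (1S,6S,7S)-7-[(1R)-1-(TBS-oxy)-2-methylpropyl]-1,4-dimethyl-6-{[(2Z)-2-methylbut-2-enoyl]oxy}-2-oxocyclohept-3-ene-1-carboxylate, via mixed anhydride 16 (not isolated)
Conditions: 15, 2,4,6-trichlorobenzoyl chloride, Et3N, toluene, rt, filter; then 14, toluene, 80 °C
Reagents that add atoms: angelic acid (15), C/C=C(/C)C(=O)O
Why: Yamaguchi esterification; the alcohol attacks the unhindered angeloyl carbonyl of 16. With no nucleophilic catalyst and no free amine in the acylation, the Z-alkene should not isomerise and the enone should not be deprotonated at C7.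

Step 13
Reactants: 17 tert-butyl (1S,6S,7S)-7-[(1R)-1-(TBS-oxy)-2-methylpropyl]-1,4-dimethyl-6-{[(2Z)-2-methylbut-2-enoyl]oxy}-2-oxocyclohept-3-ene-1-carboxylate
Product: 18 tert-butyl (1S,2S,6S,7S)-7-[(1R)-1-(TBS-oxy)-2-methylpropyl]-2-hydroxy-1,4-dimethyl-6-{[(2Z)-2-methylbut-2-enoyl]oxy}cyclohept-3-ene-1-carboxylate
Conditions: (R)-2-methyl-CBS-oxazaborolidine (0.5 equiv), catecholborane, toluene, −78 °C
Reagents that add atoms: none
Why: Corey–Bakshi–Shibata reduction; with the quaternary C1 as the large group the (R)-oxazaborolidine should deliver hydride to the α face of C10, giving the (S)-alcohol cis to C15, and the axial C15 methyl biases the substrate the same way. Catecholborane at −78 °C reduces neither the esters nor the alkenes.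

Step 14
Reactants: 18 tert-butyl (1S,2S,6S,7S)-7-[(1R)-1-(TBS-oxy)-2-methylpropyl]-2-hydroxy-1,4-dimethyl-6-{[(2Z)-2-methylbut-2-enoyl]oxy}cyclohept-3-ene-1-carboxylate; 19 benzoyl chloride
Product: 20 tert-butyl (1S,2S,6S,7S)-2-(benzoyloxy)-7-[(1R)-1-(TBS-oxy)-2-methylpropyl]-1,4-dimethyl-6-{[(2Z)-2-methylbut-2-enoyl]oxy}cyclohept-3-ene-1-carboxylate
Conditions: 19, pyridine, DMAP (cat.), CH2Cl2, 0 °C → rt
Reagents that add atoms: benzoyl chloride (19), O=C(Cl)c1ccccc1
Why: Acylation of the hindered allylic alcohol under nucleophilic catalysis by DMAP; an angelate that is already formed is stable to these conditions.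

Step 15
Reactants: 20 tert-butyl (1S,2S,6S,7S)-2-(benzoyloxy)-7-[(1R)-1-(TBS-oxy)-2-methylpropyl]-1,4-dimethyl-6-{[(2Z)-2-methylbut-2-enoyl]oxy}cyclohept-3-ene-1-carboxylate
Product: 22 (1S,2S,6S,7S)-2-(benzoyloxy)-7-[(1R)-1-(TBS-oxy)-2-methylpropyl]-1,4-dimethyl-6-{[(2Z)-2-methylbut-2-enoyl]oxy}cyclohept-3-ene-1-carboxylic acid, via trimethylsilyl ester 21 (not isolated)
Conditions: TMSOTf, 2,6-lutidine, CH2Cl2, 0 °C; aq. citric acid work-up
Reagents that add atoms: none
Why: Silyl triflate-mediated cleavage of a tert-butyl ester; O-silylation of the ester carbonyl and loss of isobutene give 21, which is hydrolysed on work-up. No protic acid or base is present, so the silyl ether, the allylic benzoate and the angelate should survive.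

Step 16
Reactants: 22 (1S,2S,6S,7S)-2-(benzoyloxy)-7-[(1R)-1-(TBS-oxy)-2-methylpropyl]-1,4-dimethyl-6-{[(2Z)-2-methylbut-2-enoyl]oxy}cyclohept-3-ene-1-carboxylic acid
Product: 24 (1S,5S,6S,7S)-6-[(1R)-1-(TBS-oxy)-2-methylpropyl]-7-(diazoacetyl)-3,7-dimethyl-5-{[(2Z)-2-methylbut-2-enoyl]oxy}cyclohept-2-en-1-yl benzoate, via acid chloride 23 (not isolated)
Conditions: 1-chloro-N,N,2-trimethylprop-1-en-1-amine, CH2Cl2, 0 °C → rt; then CH2N2 (excess), Et2O, 0 °C → rt
Reagents that add atoms: diazomethane, C=[N+]=[N-]
Why: Acylation of diazomethane as in the first stage of an Arndt–Eistert sequence; the α-chloroenamine makes the neopentyl acid chloride under neutral conditions. Excess diazomethane removes HCl as chloromethane before it can add to the diazoketone; the hindered, weakly nucleophilic TBS ether should not close onto the acyl chloride.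

Step 17
Reactants: 24 (1S,5S,6S,7S)-6-[(1R)-1-(TBS-oxy)-2-methylpropyl]-7-(diazoacetyl)-3,7-dimethyl-5-{[(2Z)-2-methylbut-2-enoyl]oxy}cyclohept-2-en-1-yl benzoate
Product: 25 (3R,3aS,4S,8S,8aS)-8-(benzoyloxy)-3-(TBS-oxy)-6,8a-dimethyl-1-oxo-3-(propan-2-yl)-1,2,3,3a,4,5,8,8a-octahydroazulen-4-yl (2Z)-2-methylbut-2-enoate
Conditions: Rh2(OAc)4 (2 mol%), CH2Cl2, rt, slow addition of 24 (final 5 mM)
Reagents that add atoms: none
Why: Rh2(OAc)4 takes up the diazo carbon of 24 and loses N2 to give an electrophilic rhodium carbene at C3. The carbene carbon approaches the C4–H bond through a five-membered arrangement (C3–C2–C1–C5–C4) and, in one concerted three-centre step, takes up the hydride-like hydrogen while the C3–C4 bond forms and rhodium leaves. The closest known reaction type is the dirhodium tetracarboxylate-catalysed 1,5 C–H insertion of α-diazoketones into ether-activated C–H bonds to give cyclopentanones. The five-membered ring is closed by this 1,5-insertion between the acyl arm on C1 and the carbinol arm on C5, which are trans-diequatorial and hence gauche, so the trans ring fusion forms without strain. The new stereocentre C4 is formed with retention, because the C–C bond takes the place of the C–H bond, so its configuration is the one set in step 1. The step needs site selectivity for C4–H: this bond is tertiary and made hydridic by the silyloxy oxygen, H6 lies on the opposite (β) face and is deactivated by the acyloxy group, H5, H10 and the C15 hydrogens would give four-membered rings, and the isopropyl methine a six-membered one. It also needs chemoselectivity over the C8=C9 alkene and the oxygen lone pairs: addition to the alkene requires the conformer with the acyl arm axial, whereas in the reactive conformer four of the five ring substituents are equatorial, and the bulky silyl group on a weakly basic oxygen disfavours oxonium ylide formation. Slow addition to the catalyst at high dilution suppresses carbene dimerisation.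

Step 18
Reactants: 25 (3R,3aS,4S,8S,8aS)-8-(benzoyloxy)-3-(TBS-oxy)-6,8a-dimethyl-1-oxo-3-(propan-2-yl)-1,2,3,3a,4,5,8,8a-octahydroazulen-4-yl (2Z)-2-methylbut-2-enoate
Product: 26 (3R,3aS,4S,8S,8aS)-8-(benzoyloxy)-3-hydroxy-6,8a-dimethyl-1-oxo-3-(propan-2-yl)-1,2,3,3a,4,5,8,8a-octahydroazulen-4-yl (2Z)-2-methylbut-2-enoate
Conditions: 48% aq. HF, MeCN, 0 °C → rt
Reagents that add atoms: none
Why: Acidic fluoride cleavage of the hindered tertiary silyl ether; base is avoided because the β-silyloxy and β-hydroxy ketone would eliminate or cleave by retro-aldol and the esters could migrate.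

Step 19
Reactants: 26 (3R,3aS,4S,8S,8aS)-8-(benzoyloxy)-3-hydroxy-6,8a-dimethyl-1-oxo-3-(propan-2-yl)-1,2,3,3a,4,5,8,8a-octahydroazulen-4-yl (2Z)-2-methylbut-2-enoate
Product: 27 (1S,3R,3aS,4S,8S,8aR)-8-(benzoyloxy)-1,3-dihydroxy-6,8a-dimethyl-3-(propan-2-yl)-1,2,3,3a,4,5,8,8a-octahydroazulen-4-yl (2Z)-2-methylbut-2-enoate
Conditions: Me4NBH(OAc)3, MeCN/AcOH (1:1), −20 °C
Reagents that add atoms: none
Why: Evans–Saksena hydroxyl-directed reduction; the C4 hydroxyl exchanges onto boron and hydride is delivered intramolecularly to the β face of the C2 ketone, which should give the trans-1,3-diol with the C2 hydroxyl α. External attack by this weak hydride is slow.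

Step 20
Reactants: 27 (1S,3R,3aS,4S,8S,8aR)-8-(benzoyloxy)-1,3-dihydroxy-6,8a-dimethyl-3-(propan-2-yl)-1,2,3,3a,4,5,8,8a-octahydroazulen-4-yl (2Z)-2-methylbut-2-enoate
Product: 28 (1S,3R,3aS,4S,8S,8aR)-1-(acetyloxy)-8-(benzoyloxy)-3-hydroxy-6,8a-dimethyl-3-(propan-2-yl)-1,2,3,3a,4,5,8,8a-octahydroazulen-4-yl (2Z)-2-methylbut-2-enoate (CNP0248576.1)
Conditions: Ac2O, pyridine, DMAP (cat.), CH2Cl2, 0 °C → rt
Reagents that add atoms: acetic anhydride, CC(=O)OC(C)=O
Why: Acetylation of the secondary C2 alcohol; the tertiary C4 alcohol, flanked by isopropyl and the ring fusion, is not acylated under these mild conditions.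

## Compound list

1 | methyl 4-methyl-3-oxopentanoate | COC(=O)CC(=O)C(C)C | starting material
2 | methyl (3S)-3-hydroxy-4-methylpentanoate | COC(=O)C[C@H](O)C(C)C | intermediate
3 | tert-butyl bromoacetate | BrCC(=O)OC(C)(C)C | starting material
4 | 4-tert-butyl 1-methyl (2R)-2-[(1R)-1-hydroxy-2-methylpropyl]butanedioate | COC(=O)[C@H](CC(=O)OC(C)(C)C)[C@H](O)C(C)C | intermediate
5 | 4-tert-butyl 1-methyl (2R)-2-[(1R)-1-{[tert-butyl(dimethyl)silyl]oxy}-2-methylpropyl]butanedioate | COC(=O)[C@H](CC(=O)OC(C)(C)C)[C@H](O[Si](C)(C)C(C)(C)C)C(C)C | intermediate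
6 | tert-butyl (3R,4R)-4-{[tert-butyl(dimethyl)silyl]oxy}-3-formyl-5-methylhexanoate | O=C[C@H](CC(=O)OC(C)(C)C)[C@H](O[Si](C)(C)C(C)(C)C)C(C)C | intermediate
7 | tert-butyl (3S,4R)-4-{[tert-butyl(dimethyl)silyl]oxy}-3-[(1S)-1-hydroxy-3-methylbut-3-en-1-yl]-5-methylhexanoate | C=C(C)C[C@H](O)[C@H](CC(=O)OC(C)(C)C)[C@H](O[Si](C)(C)C(C)(C)C)C(C)C | intermediate (not isolated)
8 | (4S,5S)-4-[(1R)-1-{[tert-butyl(dimethyl)silyl]oxy}-2-methylpropyl]-5-(2-methylprop-2-en-1-yl)oxolan-2-one | C=C(C)C[C@@H]1OC(=O)C[C@@H]1[C@H](O[Si](C)(C)C(C)(C)C)C(C)C | intermediate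
9 | (3RS,4S,5S)-4-[(1R)-1-{[tert-butyl(dimethyl)silyl]oxy}-2-methylpropyl]-3-methyl-5-(2-methylprop-2-en-1-yl)oxolan-2-one | C=C(C)C[C@@H]1OC(=O)C(C)[C@@H]1[C@H](O[Si](C)(C)C(C)(C)C)C(C)C | intermediate
10 | tert-butyl (3S,4S,5S)-4-[(1R)-1-{[tert-butyl(dimethyl)silyl]oxy}-2-methylpropyl]-3-methyl-5-(2-methylprop-2-en-1-yl)-2-oxooxolane-3-carboxylate | C=C(C)C[C@@H]1OC(=O)[C@@](C)(C(=O)OC(C)(C)C)[C@@H]1[C@H](O[Si](C)(C)C(C)(C)C)C(C)C | intermediate
11 | tert-butyl (3S,4S,5S)-4-[(1R)-1-{[tert-butyl(dimethyl)silyl]oxy}-2-methylpropyl]-2-hydroxy-3-methyl-5-(2-methylprop-2-en-1-yl)oxolane-3-carboxylate (both anomers) | C=C(C)C[C@@H]1OC(O)[C@@](C)(C(=O)OC(C)(C)C)[C@@H]1[C@H](O[Si](C)(C)C(C)(C)C)C(C)C | intermediate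
12 | tert-butyl (2S,3S,4S)-3-[(1R)-1-{[tert-butyl(dimethyl)silyl]oxy}-2-methylpropyl]-4-hydroxy-2-[(1RS)-1-hydroxyprop-2-en-1-yl]-2,6-dimethylhept-6-enoate | C=C(C)C[C@H](O)[C@@H]([C@H](O[Si](C)(C)C(C)(C)C)C(C)C)[C@](C)(C(=O)OC(C)(C)C)C(O)C=C | intermediate
13 | tert-butyl (1S,2RS,6S,7S)-7-[(1R)-1-{[tert-butyl(dimethyl)silyl]oxy}-2-methylpropyl]-2,6-dihydroxy-1,4-dimethylcyclohept-3-ene-1-carboxylate | CC(C)(C)OC(=O)[C@]1(C)C(O)C=C(C)C[C@H](O)[C@H]1[C@H](O[Si](C)(C)C(C)(C)C)C(C)C | intermediate
14 | tert-butyl (1S,6S,7S)-7-[(1R)-1-{[tert-butyl(dimethyl)silyl]oxy}-2-methylpropyl]-6-hydroxy-1,4-dimethyl-2-oxocyclohept-3-ene-1-carboxylate | CC(C)(C)OC(=O)[C@]1(C)C(=O)C=C(C)C[C@H](O)[C@H]1[C@H](O[Si](C)(C)C(C)(C)C)C(C)C | intermediate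
15 | angelic acid, (2Z)-2-methylbut-2-enoic acid | C/C=C(/C)C(=O)O | starting material
16 | (2Z)-2-methylbut-2-enoic 2,4,6-trichlorobenzoic anhydride | C/C=C(/C)C(=O)OC(=O)c1c(Cl)cc(Cl)cc1Cl | intermediate (not isolated)
17 | tert-butyl (1S,6S,7S)-7-[(1R)-1-{[tert-butyl(dimethyl)silyl]oxy}-2-methylpropyl]-1,4-dimethyl-6-{[(2Z)-2-methylbut-2-enoyl]oxy}-2-oxocyclohept-3-ene-1-carboxylate | CC(C)(C)OC(=O)[C@]1(C)C(=O)C=C(C)C[C@H](OC(=O)/C(C)=C\C)[C@H]1[C@H](O[Si](C)(C)C(C)(C)C)C(C)C | intermediate
18 | tert-butyl (1S,2S,6S,7S)-7-[(1R)-1-{[tert-butyl(dimethyl)silyl]oxy}-2-methylpropyl]-2-hydroxy-1,4-dimethyl-6-{[(2Z)-2-methylbut-2-enoyl]oxy}cyclohept-3-ene-1-carboxylate | CC(C)(C)OC(=O)[C@]1(C)[C@@H](O)C=C(C)C[C@H](OC(=O)/C(C)=C\C)[C@H]1[C@H](O[Si](C)(C)C(C)(C)C)C(C)C | intermediate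
19 | benzoyl chloride | O=C(Cl)c1ccccc1 | starting material
20 | tert-butyl (1S,2S,6S,7S)-2-(benzoyloxy)-7-[(1R)-1-{[tert-butyl(dimethyl)silyl]oxy}-2-methylpropyl]-1,4-dimethyl-6-{[(2Z)-2-methylbut-2-enoyl]oxy}cyclohept-3-ene-1-carboxylate | CC(C)(C)OC(=O)[C@]1(C)[C@@H](OC(=O)c2ccccc2)C=C(C)C[C@H](OC(=O)/C(C)=C\C)[C@H]1[C@H](O[Si](C)(C)C(C)(C)C)C(C)C | intermediate
21 | trimethylsilyl (1S,2S,6S,7S)-2-(benzoyloxy)-7-[(1R)-1-{[tert-butyl(dimethyl)silyl]oxy}-2-methylpropyl]-1,4-dimethyl-6-{[(2Z)-2-methylbut-2-enoyl]oxy}cyclohept-3-ene-1-carboxylate | C[Si](C)(C)OC(=O)[C@]1(C)[C@@H](OC(=O)c2ccccc2)C=C(C)C[C@H](OC(=O)/C(C)=C\C)[C@H]1[C@H](O[Si](C)(C)C(C)(C)C)C(C)C | intermediate (not isolated)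
22 | (1S,2S,6S,7S)-2-(benzoyloxy)-7-[(1R)-1-{[tert-butyl(dimethyl)silyl]oxy}-2-methylpropyl]-1,4-dimethyl-6-{[(2Z)-2-methylbut-2-enoyl]oxy}cyclohept-3-ene-1-carboxylic acid | OC(=O)[C@]1(C)[C@@H](OC(=O)c2ccccc2)C=C(C)C[C@H](OC(=O)/C(C)=C\C)[C@H]1[C@H](O[Si](C)(C)C(C)(C)C)C(C)C | intermediate
23 | (1S,2S,6S,7S)-2-(benzoyloxy)-7-[(1R)-1-{[tert-butyl(dimethyl)silyl]oxy}-2-methylpropyl]-1,4-dimethyl-6-{[(2Z)-2-methylbut-2-enoyl]oxy}cyclohept-3-ene-1-carbonyl chloride | ClC(=O)[C@]1(C)[C@@H](OC(=O)c2ccccc2)C=C(C)C[C@H](OC(=O)/C(C)=C\C)[C@H]1[C@H](O[Si](C)(C)C(C)(C)C)C(C)C | intermediate (not isolated)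
24 | (1S,5S,6S,7S)-6-[(1R)-1-{[tert-butyl(dimethyl)silyl]oxy}-2-methylpropyl]-7-(diazoacetyl)-3,7-dimethyl-5-{[(2Z)-2-methylbut-2-enoyl]oxy}cyclohept-2-en-1-yl benzoate | [N-]=[N+]=CC(=O)[C@]1(C)[C@@H](OC(=O)c2ccccc2)C=C(C)C[C@H](OC(=O)/C(C)=C\C)[C@H]1[C@H](O[Si](C)(C)C(C)(C)C)C(C)C | intermediate
25 | (3R,3aS,4S,8S,8aS)-8-(benzoyloxy)-3-{[tert-butyl(dimethyl)silyl]oxy}-6,8a-dimethyl-1-oxo-3-(propan-2-yl)-1,2,3,3a,4,5,8,8a-octahydroazulen-4-yl (2Z)-2-methylbut-2-enoate | C/C=C(/C)C(=O)O[C@H]1CC(C)=C[C@H](OC(=O)c2ccccc2)[C@@]2(C)C(=O)C[C@@](O[Si](C)(C)C(C)(C)C)(C(C)C)[C@H]12 | intermediate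
26 | (3R,3aS,4S,8S,8aS)-8-(benzoyloxy)-3-hydroxy-6,8a-dimethyl-1-oxo-3-(propan-2-yl)-1,2,3,3a,4,5,8,8a-octahydroazulen-4-yl (2Z)-2-methylbut-2-enoate | C/C=C(/C)C(=O)O[C@H]1CC(C)=C[C@H](OC(=O)c2ccccc2)[C@@]2(C)C(=O)C[C@@](O)(C(C)C)[C@H]12 | intermediate
27 | (1S,3R,3aS,4S,8S,8aR)-8-(benzoyloxy)-1,3-dihydroxy-6,8a-dimethyl-3-(propan-2-yl)-1,2,3,3a,4,5,8,8a-octahydroazulen-4-yl (2Z)-2-methylbut-2-enoate | C/C=C(/C)C(=O)O[C@H]1CC(C)=C[C@H](OC(=O)c2ccccc2)[C@@]2(C)[C@@H](O)C[C@@](O)(C(C)C)[C@H]12 | intermediate
28 | (1S,3R,3aS,4S,8S,8aR)-1-(acetyloxy)-8-(benzoyloxy)-3-hydroxy-6,8a-dimethyl-3-(propan-2-yl)-1,2,3,3a,4,5,8,8a-octahydroazulen-4-yl (2Z)-2-methylbut-2-enoate (CNP0248576.1) | C/C=C(/C)C(=O)O[C@H]1CC(C)=C[C@H](OC(=O)c2ccccc2)[C@@]2(C)[C@@H](OC(C)=O)C[C@@](O)(C(C)C)[C@H]12 | target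

## Step count and least certain steps

Total: 20 steps. Longest linear sequence: 20 steps, from 1 to 28.

**Step 17 (key step).** The carbene may be diverted: cyclopropanation of the C8=C9 alkene from the minor conformer with the acyl arm axial, attack by the silyl ether oxygen, or dimerisation if insertion into the crowded C4–H bond (flanked by isopropyl, the silyl ether and the ring) is slow. The fallback uses the better-behaved acceptor/acceptor carbene of a diazo β-keto ester. It sets out from acid 22, which is activated with carbonyldiimidazole and condensed with Mg(O2CCH2CO2CH2CH2SiMe3)2 to give the 2-(trimethylsilyl)ethyl β-keto ester F1. Diazo transfer with 4-acetamidobenzenesulfonyl azide and Et3N gives the α-diazo-β-keto ester F2. Rh2(OAc)4 in CH2Cl2 then closes the ring by the same 1,5-insertion to the bicyclic β-keto ester F3. Bu4NF buffered with AcOH removes the silylethyl group, and the β-keto acid loses CO2 to come back to the route at 25.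

**Step 7.** Deprotonation of the tertiary α-hydrogen, which lies on the face carrying both ring substituents, may be incomplete, or the tetrasubstituted enolate may be acylated on oxygen. The fallback sets out from 9: the enolate is quenched with CO2, a small electrophile that reacts at carbon, to give the malonic half-acid F4. This is esterified with tert-butyl 2,2,2-trichloroacetimidate (cat. BF3·OEt2), which returns to the route at 10.

**Step 5.** Facial selectivity may be poor, because the chiral borane works against the Felkin–Anh preference of 6 (C4 arm as the large group). The fallback turns this preference to advantage and sets out from 6. Barbier addition of methallyl bromide with indium in THF/H2O gives the epimeric alcohols F5, and Dess–Martin periodinane (NaHCO3) gives the β,γ-unsaturated ketone F6. Reduction with LiBH(sec-Bu)3 at −78 °C should then be Felkin–Anh controlled and give the (S)-carbinol. This rejoins the route at 7, which is lactonised to 8 as in step 5.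

**Step 12.** Acylation of the hindered C6 hydroxyl may be slow enough for Z to E isomerisation of the activated angeloyl unit, or the C6 oxygen may be lost by elimination through the dienolate of the enone. The fallback builds the Z-alkene on the ester and sets out from 14. Esterification with 2-(diphenoxyphosphoryl)propanoic acid (DCC, DMAP cat.) gives the phosphonopropionate F7. Ando olefination with acetaldehyde (KN(SiMe3)2, 18-crown-6, THF, −78 °C) gives the Z-2-methylbut-2-enoate and returns to the route at 17. The phosphonate proton is far more acidic than H7, so the base is consumed there.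

## Further compounds

F1 | step 17 | 2-(trimethylsilyl)ethyl 3-oxopropanoate carrying at C3 the cycloheptenyl unit of 24 (C1–CO–CH2–CO2CH2CH2SiMe3) | C[Si](C)(C)CCOC(=O)CC(=O)[C@]1(C)[C@@H](OC(=O)c2ccccc2)C=C(C)C[C@H](OC(=O)/C(C)=C\C)[C@H]1[C@H](O[Si](C)(C)C(C)(C)C)C(C)C
F2 | step 17 | 2-(trimethylsilyl)ethyl 2-diazo-3-oxopropanoate analogue of F1 | C[Si](C)(C)CCOC(=O)C(=[N+]=[N-])C(=O)[C@]1(C)[C@@H](OC(=O)c2ccccc2)C=C(C)C[C@H](OC(=O)/C(C)=C\C)[C@H]1[C@H](O[Si](C)(C)C(C)(C)C)C(C)C
F3 | step 17 | 25 bearing a 2-(trimethylsilyl)ethoxycarbonyl group at C3 (both C3 epimers) | C/C=C(/C)C(=O)O[C@H]1CC(C)=C[C@H](OC(=O)c2ccccc2)[C@@]2(C)C(=O)C(C(=O)OCC[Si](C)(C)C)[C@@](O[Si](C)(C)C(C)(C)C)(C(C)C)[C@H]12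
F4 | step 7 | (3R,4S,5S)-4-[(1R)-1-{[tert-butyl(dimethyl)silyl]oxy}-2-methylpropyl]-3-methyl-5-(2-methylprop-2-en-1-yl)-2-oxooxolane-3-carboxylic acid | C=C(C)C[C@@H]1OC(=O)[C@@](C)(C(=O)O)[C@@H]1[C@H](O[Si](C)(C)C(C)(C)C)C(C)C
F5 | step 5 | tert-butyl (3S,4R)-4-{[tert-butyl(dimethyl)silyl]oxy}-3-(1-hydroxy-3-methylbut-3-en-1-yl)-5-methylhexanoate (both carbinol epimers) | C=C(C)CC(O)[C@H](CC(=O)OC(C)(C)C)[C@H](O[Si](C)(C)C(C)(C)C)C(C)C
F6 | step 5 | tert-butyl (3R,4R)-4-{[tert-butyl(dimethyl)silyl]oxy}-5-methyl-3-(3-methylbut-3-enoyl)hexanoate | C=C(C)CC(=O)[C@H](CC(=O)OC(C)(C)C)[C@H](O[Si](C)(C)C(C)(C)C)C(C)C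
F7 | step 12 | 14 esterified at O6 with 2-(diphenoxyphosphoryl)propanoic acid | CC(C)(C)OC(=O)[C@]1(C)C(=O)C=C(C)C[C@H](OC(=O)C(C)P(=O)(Oc2ccccc2)Oc2ccccc2)[C@H]1[C@H](O[Si](C)(C)C(C)(C)C)C(C)C
A1 | alternative 1 | (5R)-2-diazo-6-methyl-5-(4-methylphenyl)-5-[(triethylsilyl)oxy]heptan-3-one | CC(=[N+]=[N-])C(=O)C[C@@](O[Si](CC)(CC)CC)(C(C)C)c1ccc(C)cc1
A2 | alternative 1 | 6,8a-dimethyl-3-(propan-2-yl)-3-[(triethylsilyl)oxy]-3,8a-dihydroazulen-1(2H)-one (C1 and C4 as in the target) | C[C@@]12C=CC(C)=CC=C1[C@](O[Si](CC)(CC)CC)(C(C)C)CC2=O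
A3 | alternative 2 | cyclopenta[c]pyran with tributylstannyl at C6, isopropenyl at C9 (trans to tin), methoxymethyl ether at C10, TBS ether at C2 and triethylsilyl ether at C4 | CCCC[Sn](CCCC)(CCCC)[C@H]1O[C@H](C(C)=C)[C@H](OCOC)[C@@]2(C)[C@@H](O[Si](C)(C)C(C)(C)C)C[C@@](O[Si](CC)(CC)CC)(C(C)C)[C@H]12
A4 | alternative 2 | daucene core with free C6 hydroxyl, C10 methoxymethyl ether, C2 TBS ether and C4 triethylsilyl ether | O[C@H]1CC(C)=C[C@H](OCOC)[C@@]2(C)[C@@H](O[Si](C)(C)C(C)(C)C)C[C@@](O[Si](CC)(CC)CC)(C(C)C)[C@H]12
A5 | alternative 3 | (4S)-4-{[tert-butyl(dimethyl)silyl]oxy}-2,6-dimethylcyclohepta-2,6-dien-1-one | CC1=C[C@@H](O[Si](C)(C)C(C)(C)C)CC(C)=CC1=O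
A6 | alternative 3 | cycloheptenone with 1-ethoxyvinyl at C5, TBS ether at C6 and hydroxymethyl on quaternary C1 | C=C(OCC)[C@@H]1[C@@H](O[Si](C)(C)C(C)(C)C)CC(C)=CC(=O)[C@@]1(C)CO
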